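## Structural features

The target is a 2,3-dihydro-1-benzofuran: the five-membered ring O1–C2–C3–C3a–C7a is fused through C3a–C7a to benzene ring A (C3a, C4, C5, C6, C7, C7a). C2 carries a 2,4-dihydroxyphenyl ring, C3 a 3,5-dihydroxyphenyl ring, C4 a hydroxyl group, and C6 a CH2CH2 chain that ends in a 4-hydroxyphenyl ring. C2 and C3 are adjacent stereocentres, both S, with the two aryl groups trans across the ring. Ring A is a 5-alkylresorcinol unit in which C3a lies between the two oxygen-bearing carbons C4 and C7a, the most hindered site for joining C3 to a finished arene. The fragile element is the O1–C2 bond, a benzylic aryl ether whose carbon is activated by ortho and para oxygen on the C2 aryl ring. It behaves like a 2,4-dialkoxybenzyl ether, so protic or Lewis acids can ionise it, with epimerisation, ring opening or elimination towards C3, and the six free phenols add sensitivity to oxidants and base. The difficulty is therefore twofold: the substitution pattern of ring A around C3a, and a trans stereodiad that must survive the unmasking of six hydroxyl groups without acid. The key step uses the fact that ring A is made of three two-carbon units (C3a–C4, C5–C6, C7–C7a), two of which are already joined by the chain O1–C2–C3, so one alkyne cyclotrimerisation closes ring A and the dihydrofuran ring around a stereodiad prepared in an open chain.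

## Logic of the disconnections

20 to 19: the five phenolic O–CH2Ph bonds are cut. Benzyl ethers are chosen so that the last step is a neutral hydrogenolysis; methyl ethers would need a boron trihalide, which the O1–C2 bond is not expected to survive. The gain is five phenols masked in a form stable to bases, organometallics, fluoride and peroxide. The demand is that hydrogenolysis stops before the O1–C2 bond, which is also benzylic, is attacked.

19 to 17 (through 18): the C4–O bond is traced back to a C4–Si bond. Silicon is needed at C4 in any case to steer the cycloaddition. A benzyl group on silicon makes the silane as inert as a trialkylsilane in all earlier steps, yet fluoride alone converts it into an oxidisable silanol; a trimethylsilyl group would require boron–silicon exchange with a Lewis acid. The gain is an acid-free entry to the C4 hydroxyl. The demand is that fluoride expels benzyl and not the ring carbon, and that the aryl group migrates from a hindered silicon.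

17 to 12 and 16: C3a–C7a, C4–C5 and C6–C7 are cut, opening both fused rings. Building ring A from alkynes avoids any substitution at C3a. The gain is two rings and three C–C bonds traded for an acyclic diyne and a terminal alkyne, with the stereodiad left alone. The demand is regiocontrol in the insertion of 16 and survival of a benzylic ynol ether.

12 to 9 and 10 (through 11): the O–C(sp) bond is cut, and the two carbons that become C7a and C7 come from 10. The ynol ether is the least stable function of the route and is therefore installed immediately before the key step. The demand is that strong bases are used next to an acidic, doubly activated C–H and a silylalkyne.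

9 to 6 and 7 (through 8): the C–C bond between the two future ring stereocentres is cut. The leaving group is placed on the fragment whose oxygens are meta to the benzylic carbon and cannot stabilise a cation, and the 2,4-dioxygenated ring enters as the aldehyde; the reverse assignment would give an unusable sulfonate. The gain is that one carbinol stereocentre generates the whole diad. The demand is faithful centre-to-axis-to-centre chirality transfer and anti selectivity.

6 to 5, then 5 to 3 and 4: the O–S bond and then the carbinol–alkyne bond are cut. This alkynylation is the only step in which absolute configuration comes from a catalyst. The demand is high enantioselectivity with an aromatic aldehyde.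

3 to 1 and 2: the Si–C(sp) bond is cut, giving two commercial reagents.

16 to 13 and 14 (through 15): the bond between the two CH2 groups is cut. The nucleophile must therefore be a three-carbon propargyl anion equivalent; an acetylide would give a chain one carbon short.

## Other disconnections considered

Alternative 1: The cut removes both aryl groups from C2 and C3, leaving the aromatic benzofuran A1, the arylboronic ester A2 and the aryl triflate A3. In the forward step A1 is lithiated at C2 and added to A2 to give the boronate complex A4. With Pd(OAc)2 and a chiral MandyPhos ligand, the arylpalladium derived from A3 attacks C3 while the 2,4-dimethoxyphenyl group shifts from boron to C2 on the opposite face; reductive elimination then gives the boronic ester A5. Stereoretentive protodeboronation and deprotection would follow.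
- In its favour: both C–aryl bonds and both stereocentres arise in one catalytic enantioselective step, the trans relationship follows from the anti addition across C2=C3, and ring A never has to be built, so no ynol ether and no silicon-to-oxygen exchange are needed.
- Against it here: C3 is peri to the C4 oxygen, so the arylpalladium must reach a hindered, electron-rich position, and the migrating aryl group has an ortho substituent. Dearomative couplings of this kind are better supported for indoles than for benzofurans with aryl electrophiles. The tertiary α-oxygenated boronic ester A5 must lose boron with retention beside an ionisable O1–C2 bond. A1 needs four to five steps of its own, and its methyl ethers raise the same acid problem at the end.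
- Comparison: on convergence and step economy this alternative is the equal of the chosen plan or better. On mechanism the chosen plan separates the problems (stereodiad through a closed transition state in an open chain, ring formation without stereochemical consequence), whereas here enantiocontrol, diastereocontrol and regiochemistry all depend on one step. On structure the chosen plan builds ring A around the crowded C3a, while this alternative has to functionalise the crowded C3 next to C4–O.

Alternative 2: The cut is C3–C3a, made by a 1,2-shift of ring A. The enantioenriched flavanone A6, with PhI(OAc)2, HC(OMe)3 and catalytic H2SO4, is iodinated at the α-carbon through its enol ether, ring A migrates from the ketal carbon, and the pyranone contracts to the trans ester A7.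
- In its favour: flavanones are quickly made from chalcones, the reagents are cheap, no transition metal is needed, and ring A arrives complete with its oxygen.
- Against it here: A7 carries a carboxylate at C3 and not the 3,5-dioxygenated aryl ring, so the C3–aryl bond would still have to be made (for instance by decarboxylative arylation), which adds steps and resets C3. The acidic, oxidising medium also meets a very electron-rich 2,4-dimethoxyphenyl ring, which invites the competing shift of that ring, ring iodination, and acid-mediated opening of the pyranone that would erode C2.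
- Comparison: it is the equal or better in reagent cost and in avoiding a labile ynol ether. It is weaker on structure, since it does not deliver the full skeleton, and on mechanism, since the wanted migration competes with that of a more electron-rich ring. Its step count would be higher than that of the chosen plan.

Alternative 3: The cut removes O1–C2 and C2–C3 with ring A at the cyclohexanedione oxidation level. The ylide from the chiral sulfonium salt A9 (for example a trans-2,5-dimethylthiolanium salt, used as the enantiomer selected for the 2S,3S product) adds through carbon to the arylidene carbon of A8, and the enolate oxygen displaces the sulfide to give the ketone A10. Aromatisation of the carbocycle and deprotection would follow.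
- In its favour: three simple components; the C4 oxygen is inherent; the ring and both stereocentres are set in one metal-free step; trans follows from the anti-periplanar closure; the C6 mixture disappears on aromatisation.
- Against it here: A9 is a 2,4-dimethoxybenzyl sulfonium salt and is prone to ionise; the chiral sulfide is stoichiometric and its control over such an ylide is uncertain; A8 tends to add a second dione. Aromatising A10 needs an oxidant that does not dehydrogenate C2–C3 to the fully aromatic benzofuran, which would erase both stereocentres.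
- Comparison: on step count it is the equal of the chosen plan or better, and it solves the C4 oxygen more directly than the silicon route. On mechanism the chosen plan keeps the finished stereodiad away from oxidants and acids, whereas this alternative ends with an oxidation on the stereodefined heterocycle.

Key step: step 7

Assumptions (remarks on the chemistry):
- 4, 7 and 13 are taken as commercial benzyl ethers.
- (S,S)-ProPhenol is taken to deliver the alkynyl group to the Si face of 4. If ester analysis of 5 with a chiral derivatising acid shows the opposite sense, the (R,R)-ligand is used and nothing else changes.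
- The axial descriptor of 8 and the centre descriptors of 9 follow from anti SN2' palladation, retentive transmetallation and addition on the metal-bearing face.

## Route

Step 1
Reactants: 1 benzylchlorodimethylsilane; 2 ethynylmagnesium bromide
Product: 3 benzyl(ethynyl)dimethylsilane
Conditions: THF, 0 °C → rt
Reagents that add atoms: none
Why: Nucleophilic substitution at silicon by an alkynyl Grignard reagent; the Si–Cl bond is displaced cleanly and the benzyl–silicon bond is inert to the reagent.

Step 2
Reactants: 4 3,5-bis(benzyloxy)benzaldehyde; 3 benzyl(ethynyl)dimethylsilane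
Product: 5 (1R)-3-[benzyl(dimethyl)silyl]-1-[3,5-bis(benzyloxy)phenyl]prop-2-yn-1-ol
Conditions: 3 (2 equiv), Me2Zn (2 equiv), (S,S)-ProPhenol (10 mol %), Ph3P=O (20 mol %), PhMe, 0 °C
Reagents that add atoms: none
Why: Catalytic enantioselective addition of an alkynylzinc to a non-enolisable aromatic aldehyde (dinuclear zinc–ProPhenol catalysis); the new stereocentre (R) is set by ligand-controlled delivery of the alkynyl group to the Si face of the aldehyde.

Step 3
Reactants: 5 (1R)-3-[benzyl(dimethyl)silyl]-1-[3,5-bis(benzyloxy)phenyl]prop-2-yn-1-ol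
Product: 6 (1R)-3-[benzyl(dimethyl)silyl]-1-[3,5-bis(benzyloxy)phenyl]prop-2-yn-1-yl methanesulfonate
Conditions: (MeSO2)2O (1.3 equiv), Et3N, CH2Cl2, −40 °C; cold aqueous work-up, used crude at once
Reagents that add atoms: methanesulfonic anhydride, CS(=O)(=O)OS(C)(=O)=O
Why: O-Sulfonylation with retention at carbon; the anhydride keeps chloride out of the flask, and the meta-placed benzyloxy groups cannot stabilise a benzylic cation by resonance, so the sulfonate should last through a cold work-up.

Step 4
Reactants: 6 (1R)-3-[benzyl(dimethyl)silyl]-1-[3,5-bis(benzyloxy)phenyl]prop-2-yn-1-yl methanesulfonate; 7 2,4-bis(benzyloxy)benzaldehyde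
Product: 9 (1S,2S)-4-[benzyl(dimethyl)silyl]-1-[2,4-bis(benzyloxy)phenyl]-2-[3,5-bis(benzyloxy)phenyl]but-3-yn-1-ol, via allenylzinc 8 (not isolated)
Conditions: Pd(OAc)2 (5 mol %), PPh3 (5 mol %), Et2Zn (3 equiv), THF, −78 → −20 °C
Reagents that add atoms: none
Why: Palladium-catalysed zincation of a propargylic sulfonate followed by SE2' addition of the allenylzinc to an aldehyde: zerovalent palladium displaces the sulfonate anti (SN2'), transmetallation to zinc keeps the axis (8, aS), and the aldehyde reacts through a closed six-membered transition state on the zinc-bearing face with its aryl group turned away from the allene substituent. The propargylic centre of 9 (C2, later ring C3) is thus the inverted carbinol centre of 6 (S), and the carbinol centre (C1, later ring C2) follows as anti (S).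

Step 5
Reactants: 9 (1S,2S)-4-[benzyl(dimethyl)silyl]-1-[2,4-bis(benzyloxy)phenyl]-2-[3,5-bis(benzyloxy)phenyl]but-3-yn-1-ol; 10 trichloroethylene
Product: 12 benzyl[(3S,4S)-4-[2,4-bis(benzyloxy)phenyl]-3-[3,5-bis(benzyloxy)phenyl]-4-(ethynyloxy)but-1-yn-1-yl]dimethylsilane, via dichlorovinyl ether 11 (not isolated)
Conditions: KH (1.3 equiv), THF, 0 °C; 10 (1.1 equiv), −50 °C → rt; n-BuLi (2.4 equiv), −78 °C; H2O, −78 → 0 °C; kept cold, used at once
Reagents that add atoms: none
Why: Two-stage ynol ether synthesis: the potassium alkoxide adds to dichloroacetylene formed in the flask from 10 to give the (E)-1,2-dichlorovinyl ether, and n-BuLi then causes elimination and chlorine–lithium exchange to the lithium alkynyl ether, which is protonated on quench. No bond to either stereocentre is broken, so the (S,S) diad is carried over unchanged.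

Step 6
Reactants: 13 1-(benzyloxy)-4-(chloromethyl)benzene; 14 trimethyl(prop-1-yn-1-yl)silane
Product: 16 1-(benzyloxy)-4-(but-3-yn-1-yl)benzene, via silylated alkyne 15 (not isolated)
Conditions: 14, n-BuLi, THF, −78 → 0 °C; 13, −78 °C → rt; then MeOH, K2CO3, rt
Reagents that add atoms: none
Why: Propargylic lithiation of 14 and SN2 alkylation by the benzylic chloride, with the silyl group directing bond formation to the propargylic terminus; basic methanolysis then removes the C-silyl group to free the terminal alkyne.

Step 7
Reactants: 12 benzyl[(3S,4S)-4-[2,4-bis(benzyloxy)phenyl]-3-[3,5-bis(benzyloxy)phenyl]-4-(ethynyloxy)but-1-yn-1-yl]dimethylsilane; 16 1-(benzyloxy)-4-(but-3-yn-1-yl)benzene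
Product: 17 benzyl[(2S,3S)-2-[2,4-bis(benzyloxy)phenyl]-3-[3,5-bis(benzyloxy)phenyl]-6-{2-[4-(benzyloxy)phenyl]ethyl}-2,3-dihydro-1-benzofuran-4-yl]dimethylsilane
Conditions: Cp*RuCl(cod) (10 mol %), 16 (3 equiv), ClCH2CH2Cl, 20 °C, 12 added over 4 h
Reagents that add atoms: none
Why: Ruthenium-catalysed (2+2+2) alkyne cyclotrimerisation: after loss of cod, oxidative cyclisation of the two tethered alkynes of 12 gives a ruthenacyclopentadiene (C3a–C7a formed), which inserts 16 and reductively eliminates the arene (C4–C5 and C6–C7 formed). The closest known reaction type is the Cp*RuCl-catalysed cycloaddition of unsymmetrical 1,6-diynes with terminal alkynes, and heteroatom-substituted alkynes such as ynamides and alkynyl ethers are established partners in metal-catalysed cyclotrimerisation. The dihydrofuran ring closes in the oxidative cyclisation, because the three-atom tether O1–C2–C3 holds both alkynes on the metal and C3a–C7a becomes the last bond of the five-membered ring. Ring A closes in the insertion and reductive elimination as a six-membered carbocycle made only of the six alkyne carbons, and it is aromatic as soon as it forms. No stereocentre is created, and since no bond to C2 or C3 is made or broken and no acid or base is present, the trans diad of step 4 is carried through unchanged. The step needs regioselectivity in the insertion of 16 and preference for cross- over self-coupling: the benzyl(dimethyl)silyl group on the ruthenacycle carbon that becomes C4 pushes the substituted carbon of 16 to the far side, so the chain ends at C6, meta to silicon, and slow addition of 12 to an excess of 16 suppresses dimerisation of the diyne. Room temperature keeps the benzylic ynol ether away from its thermal sigmatropic and retro-ene pathways.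

Step 8
Reactants: 17 benzyl[(2S,3S)-2-[2,4-bis(benzyloxy)phenyl]-3-[3,5-bis(benzyloxy)phenyl]-6-{2-[4-(benzyloxy)phenyl]ethyl}-2,3-dihydro-1-benzofuran-4-yl]dimethylsilane
Product: 19 (2S,3S)-2-[2,4-bis(benzyloxy)phenyl]-3-[3,5-bis(benzyloxy)phenyl]-6-{2-[4-(benzyloxy)phenyl]ethyl}-2,3-dihydro-1-benzofuran-4-ol, via arylsilanol 18 (not isolated)
Conditions: TBAF (3 equiv), THF, 0 °C → rt; then KHCO3, 30% H2O2, MeOH, 40 °C
Reagents that add atoms: hydrogen peroxide, OO
Why: Fluoride cleaves the benzyl–silicon bond (benzyl is the best carbanion leaving group on this silicon) to give silanol 18, whose aryl–silicon bond then undergoes Tamao–Fleming oxidation with buffered hydrogen peroxide at the same ring carbon. No acid is involved, so the O1–C2 bond and both stereocentres are not at risk.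

Step 9
Reactants: 19 (2S,3S)-2-[2,4-bis(benzyloxy)phenyl]-3-[3,5-bis(benzyloxy)phenyl]-6-{2-[4-(benzyloxy)phenyl]ethyl}-2,3-dihydro-1-benzofuran-4-ol
Product: 20 (2S,3S)-2-(2,4-dihydroxyphenyl)-3-(3,5-dihydroxyphenyl)-6-[2-(4-hydroxyphenyl)ethyl]-2,3-dihydro-1-benzofuran-4-ol
Conditions: H2 (1 atm), 10% Pd/C, EtOAc–MeOH, rt, under exclusion of air on work-up
Reagents that add atoms: none
Why: Catalytic hydrogenolysis of five primary aryl benzyl ethers under neutral conditions; these unhindered O–CH2Ph bonds should be cleaved well before the secondary, ring-held O1–C2 bond, and the reaction is stopped when the last benzyl group has gone. The stereocentres are not involved.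

## Compound list

1 | benzylchlorodimethylsilane | C[Si](C)(Cl)Cc1ccccc1 | starting material
2 | ethynylmagnesium bromide | C#C[Mg]Br | starting material
3 | benzyl(ethynyl)dimethylsilane | C#C[Si](C)(C)Cc1ccccc1 | intermediate
4 | 3,5-bis(benzyloxy)benzaldehyde | O=Cc1cc(OCc2ccccc2)cc(OCc2ccccc2)c1 | starting material
5 | (1R)-3-[benzyl(dimethyl)silyl]-1-[3,5-bis(benzyloxy)phenyl]prop-2-yn-1-ol | O[C@@H](C#C[Si](C)(C)Cc1ccccc1)c1cc(OCc2ccccc2)cc(OCc2ccccc2)c1 | intermediate
6 | (1R)-3-[benzyl(dimethyl)silyl]-1-[3,5-bis(benzyloxy)phenyl]prop-2-yn-1-yl methanesulfonate | CS(=O)(=O)O[C@@H](C#C[Si](C)(C)Cc1ccccc1)c1cc(OCc2ccccc2)cc(OCc2ccccc2)c1 | intermediate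
7 | 2,4-bis(benzyloxy)benzaldehyde | O=Cc1ccc(OCc2ccccc2)cc1OCc1ccccc1 | starting material
8 | (aS)-ethyl{1-[benzyl(dimethyl)silyl]-3-[3,5-bis(benzyloxy)phenyl]propa-1,2-dien-1-yl}zinc | CC[Zn]C([Si](C)(C)Cc1ccccc1)=[C@@]=C([H])c1cc(OCc2ccccc2)cc(OCc2ccccc2)c1 | intermediate (not isolated)
9 | (1S,2S)-4-[benzyl(dimethyl)silyl]-1-[2,4-bis(benzyloxy)phenyl]-2-[3,5-bis(benzyloxy)phenyl]but-3-yn-1-ol | O[C@H](c1ccc(OCc2ccccc2)cc1OCc1ccccc1)[C@H](C#C[Si](C)(C)Cc1ccccc1)c1cc(OCc2ccccc2)cc(OCc2ccccc2)c1 | intermediate
10 | trichloroethylene | ClC=C(Cl)Cl | starting material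
11 | benzyl[(3S,4S)-4-[2,4-bis(benzyloxy)phenyl]-3-[3,5-bis(benzyloxy)phenyl]-4-{[(E)-1,2-dichloroethenyl]oxy}but-1-yn-1-yl]dimethylsilane | Cl/C=C(/Cl)O[C@H](c1ccc(OCc2ccccc2)cc1OCc1ccccc1)[C@H](C#C[Si](C)(C)Cc1ccccc1)c1cc(OCc2ccccc2)cc(OCc2ccccc2)c1 | intermediate (not isolated)
12 | benzyl[(3S,4S)-4-[2,4-bis(benzyloxy)phenyl]-3-[3,5-bis(benzyloxy)phenyl]-4-(ethynyloxy)but-1-yn-1-yl]dimethylsilane | C#CO[C@H](c1ccc(OCc2ccccc2)cc1OCc1ccccc1)[C@H](C#C[Si](C)(C)Cc1ccccc1)c1cc(OCc2ccccc2)cc(OCc2ccccc2)c1 | intermediate
13 | 1-(benzyloxy)-4-(chloromethyl)benzene | ClCc1ccc(OCc2ccccc2)cc1 | starting material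
14 | trimethyl(prop-1-yn-1-yl)silane | CC#C[Si](C)(C)C | starting material
15 | {4-[4-(benzyloxy)phenyl]but-1-yn-1-yl}trimethylsilane | C[Si](C)(C)C#CCCc1ccc(OCc2ccccc2)cc1 | intermediate (not isolated)
16 | 1-(benzyloxy)-4-(but-3-yn-1-yl)benzene | C#CCCc1ccc(OCc2ccccc2)cc1 | intermediate
17 | benzyl[(2S,3S)-2-[2,4-bis(benzyloxy)phenyl]-3-[3,5-bis(benzyloxy)phenyl]-6-{2-[4-(benzyloxy)phenyl]ethyl}-2,3-dihydro-1-benzofuran-4-yl]dimethylsilane | c1ccccc1COc1ccc(CCc2cc([Si](C)(C)Cc3ccccc3)c3c(c2)O[C@H](c2ccc(OCc4ccccc4)cc2OCc2ccccc2)[C@H]3c2cc(OCc3ccccc3)cc(OCc3ccccc3)c2)cc1 | intermediate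
18 | [(2S,3S)-2-[2,4-bis(benzyloxy)phenyl]-3-[3,5-bis(benzyloxy)phenyl]-6-{2-[4-(benzyloxy)phenyl]ethyl}-2,3-dihydro-1-benzofuran-4-yl]dimethylsilanol | c1ccccc1COc1ccc(CCc2cc([Si](C)(C)O)c3c(c2)O[C@H](c2ccc(OCc4ccccc4)cc2OCc2ccccc2)[C@H]3c2cc(OCc3ccccc3)cc(OCc3ccccc3)c2)cc1 | intermediate (not isolated)
19 | (2S,3S)-2-[2,4-bis(benzyloxy)phenyl]-3-[3,5-bis(benzyloxy)phenyl]-6-{2-[4-(benzyloxy)phenyl]ethyl}-2,3-dihydro-1-benzofuran-4-ol | c1ccccc1COc1ccc(CCc2cc(O)c3c(c2)O[C@H](c2ccc(OCc4ccccc4)cc2OCc2ccccc2)[C@H]3c2cc(OCc3ccccc3)cc(OCc3ccccc3)c2)cc1 | intermediate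
20 | (2S,3S)-2-(2,4-dihydroxyphenyl)-3-(3,5-dihydroxyphenyl)-6-[2-(4-hydroxyphenyl)ethyl]-2,3-dihydro-1-benzofuran-4-ol (CNP0329616.1) | Oc1ccc(CCc2cc(O)c3c(c2)O[C@H](c2ccc(O)cc2O)[C@H]3c2cc(O)cc(O)c2)cc1 | target

## Step count and least certain steps

Total: 9 steps. Longest linear sequence: 8 steps (1, 2, 3, 4, 5, 7, 8, 9); step 6 is the side branch.

**Step 7 (key step).** The benzylic ynol ether may be lost by sigmatropic rearrangement or elimination to a ketene before the ruthenacycle forms. Regiocontrol may leak, placing the chain at C5. The diyne may self-couple when the monoalkyne inserts slowly. The fallback sets out from 12 and comes back at 17, and it moves the side chain out of the cycloaddition into a cross-coupling. 12 is cycloadded under the same catalyst with commercial 2-ethynyl-4,4,5,5-tetramethyl-1,3,2-dioxaborolane, a bulkier and more reactive partner, to give 2-[(2S,3S)-4-[benzyl(dimethyl)silyl]-2-[2,4-bis(benzyloxy)phenyl]-3-[3,5-bis(benzyloxy)phenyl]-2,3-dihydro-1-benzofuran-6-yl]-4,4,5,5-tetramethyl-1,3,2-dioxaborolane F1. Suzuki–Miyaura coupling of F1 with (E)-1-(benzyloxy)-4-(2-bromoethenyl)benzene F2 (PdCl2(dppf), K3PO4, dioxane–water) should give the 6-styryl compound benzyl[(2S,3S)-2-[2,4-bis(benzyloxy)phenyl]-3-[3,5-bis(benzyloxy)phenyl]-6-{(E)-2-[4-(benzyloxy)phenyl]ethenyl}-2,3-dihydro-1-benzofuran-4-yl]dimethylsilane F3. Diimide reduction of the alkene (TsNHNH2, NaOAc, aqueous THF, reflux), which leaves benzyl ethers and the O1–C2 bond alone, returns to 17.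

**Step 4.** The sulfonate may ionise before oxidative addition. Enantiomeric purity may erode if the aryl-substituted allenylzinc equilibrates through its propargylic isomer faster than it adds. The anti preference may be weaker with an aromatic aldehyde than with a branched aliphatic one. The fallback sets out from 5 and comes back at 9, and it replaces the zinc reagent by an isolable, configurationally stable boron reagent. 5 is converted with methyl chloroformate and pyridine into (1R)-3-[benzyl(dimethyl)silyl]-1-[3,5-bis(benzyloxy)phenyl]prop-2-yn-1-yl methyl carbonate F4. Anti SN2' borylation of F4 (B2pin2, Pd(PPh3)4, CuI, THF) gives the allenylboronic ester (aR)-2-{1-[benzyl(dimethyl)silyl]-3-[3,5-bis(benzyloxy)phenyl]propa-1,2-dien-1-yl}-4,4,5,5-tetramethyl-1,3,2-dioxaborolane F5. F5 is combined with 7 in toluene under diphenyl phosphate catalysis; the closed six-membered transition state should lead to the same anti alcohol 9.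

**Step 5.** The potassium alkoxide may fragment back to 7 and a stabilised propargyl or allenyl anion. Alkoxide may strip silicon from the alkyne. n-BuLi may deprotonate the doubly activated C–H next to the alkyne, with epimerisation or elimination. The fallback sets out from 9 and comes back at 12, and it never generates a free alkoxide. 9 is formylated with acetic formic anhydride and pyridine to the formate (1S,2S)-4-[benzyl(dimethyl)silyl]-1-[2,4-bis(benzyloxy)phenyl]-2-[3,5-bis(benzyloxy)phenyl]but-3-yn-1-yl formate F6. Dibromo-olefination of the formyl group (CBr4, PPh3, Et3N, CH2Cl2, 0 °C) gives the 2,2-dibromovinyl ether benzyl[(3S,4S)-4-[2,4-bis(benzyloxy)phenyl]-3-[3,5-bis(benzyloxy)phenyl]-4-[(2,2-dibromoethenyl)oxy]but-1-yn-1-yl]dimethylsilane F7. Corey–Fuchs-type elimination and bromine–lithium exchange (n-BuLi, 2 equiv, THF, −78 °C, then water) gives 12.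

**Step 8.** Fluoride may detach the whole silyl group from C4 (protodesilylation) and not the benzyl group alone. Migration of the ring carbon from a hindered silicon to oxygen may be slow. The fallback sets out from 17 and comes back at 20, and it reverses the order of events so that a Lewis acid becomes tolerable. 17 is hydrogenolysed first (H2, Pd/C) to the pentaphenol 4-[(2S,3S)-4-[benzyl(dimethyl)silyl]-3-(3,5-dihydroxyphenyl)-6-[2-(4-hydroxyphenyl)ethyl]-2,3-dihydro-1-benzofuran-2-yl]benzene-1,3-diol F8. Acetylation (Ac2O, pyridine) gives the pentaacetate F9, in which the acetoxy groups withdraw electron density from the C2 aryl ring and so protect the O1–C2 bond against ionisation. Ipso-borodesilylation of F9 with BCl3 (CH2Cl2, −78 → 0 °C), then brief treatment with H2O2 and K2CO3 in methanol, oxidises the arylborane and removes the acetates to give 20.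

## Further compounds

F1 | step 7 | 2-[(2S,3S)-4-[benzyl(dimethyl)silyl]-2-[2,4-bis(benzyloxy)phenyl]-3-[3,5-bis(benzyloxy)phenyl]-2,3-dihydro-1-benzofuran-6-yl]-4,4,5,5-tetramethyl-1,3,2-dioxaborolane | CC1(C)OB(OC1(C)C)c1cc([Si](C)(C)Cc2ccccc2)c2c(c1)O[C@H](c1ccc(OCc3ccccc3)cc1OCc1ccccc1)[C@H]2c1cc(OCc2ccccc2)cc(OCc2ccccc2)c1
F2 | step 7 | (E)-1-(benzyloxy)-4-(2-bromoethenyl)benzene | Br/C=C/c1ccc(OCc2ccccc2)cc1
F3 | step 7 | benzyl[(2S,3S)-2-[2,4-bis(benzyloxy)phenyl]-3-[3,5-bis(benzyloxy)phenyl]-6-{(E)-2-[4-(benzyloxy)phenyl]ethenyl}-2,3-dihydro-1-benzofuran-4-yl]dimethylsilane | c1ccccc1COc1ccc(/C=C/c2cc([Si](C)(C)Cc3ccccc3)c3c(c2)O[C@H](c2ccc(OCc4ccccc4)cc2OCc2ccccc2)[C@H]3c2cc(OCc3ccccc3)cc(OCc3ccccc3)c2)cc1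
F4 | step 4 | (1R)-3-[benzyl(dimethyl)silyl]-1-[3,5-bis(benzyloxy)phenyl]prop-2-yn-1-yl methyl carbonate | COC(=O)O[C@@H](C#C[Si](C)(C)Cc1ccccc1)c1cc(OCc2ccccc2)cc(OCc2ccccc2)c1
F5 | step 4 | (aR)-2-{1-[benzyl(dimethyl)silyl]-3-[3,5-bis(benzyloxy)phenyl]propa-1,2-dien-1-yl}-4,4,5,5-tetramethyl-1,3,2-dioxaborolane | CC1(C)OB(OC1(C)C)C([Si](C)(C)Cc1ccccc1)=[C@@]=C([H])c1cc(OCc2ccccc2)cc(OCc2ccccc2)c1
F6 | step 5 | (1S,2S)-4-[benzyl(dimethyl)silyl]-1-[2,4-bis(benzyloxy)phenyl]-2-[3,5-bis(benzyloxy)phenyl]but-3-yn-1-yl formate | O=CO[C@H](c1ccc(OCc2ccccc2)cc1OCc1ccccc1)[C@H](C#C[Si](C)(C)Cc1ccccc1)c1cc(OCc2ccccc2)cc(OCc2ccccc2)c1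
F7 | step 5 | benzyl[(3S,4S)-4-[2,4-bis(benzyloxy)phenyl]-3-[3,5-bis(benzyloxy)phenyl]-4-[(2,2-dibromoethenyl)oxy]but-1-yn-1-yl]dimethylsilane | BrC(Br)=CO[C@H](c1ccc(OCc2ccccc2)cc1OCc1ccccc1)[C@H](C#C[Si](C)(C)Cc1ccccc1)c1cc(OCc2ccccc2)cc(OCc2ccccc2)c1
F8 | step 8 | 4-[(2S,3S)-4-[benzyl(dimethyl)silyl]-3-(3,5-dihydroxyphenyl)-6-[2-(4-hydroxyphenyl)ethyl]-2,3-dihydro-1-benzofuran-2-yl]benzene-1,3-diol | Oc1ccc(CCc2cc([Si](C)(C)Cc3ccccc3)c3c(c2)O[C@H](c2ccc(O)cc2O)[C@H]3c2cc(O)cc(O)c2)cc1
F9 | step 8 | pentaacetate of F8: (2S,3S)-4-[benzyl(dimethyl)silyl]-2-(2,4-diacetoxyphenyl)-3-(3,5-diacetoxyphenyl)-6-[2-(4-acetoxyphenyl)ethyl]-2,3-dihydro-1-benzofuran | CC(=O)Oc1ccc(CCc2cc([Si](C)(C)Cc3ccccc3)c3c(c2)O[C@H](c2ccc(OC(C)=O)cc2OC(C)=O)[C@H]3c2cc(OC(C)=O)cc(OC(C)=O)c2)cc1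
A1 | alternative 1 | 4-methoxy-6-[2-(4-methoxyphenyl)ethyl]-1-benzofuran | COc1ccc(CCc2cc(OC)c3ccoc3c2)cc1
A2 | alternative 1 | 2-(2,4-dimethoxyphenyl)-4,4,5,5-tetramethyl-1,3,2-dioxaborolane | COc1ccc(B2OC(C)(C)C(C)(C)O2)c(OC)c1
A3 | alternative 1 | 3,5-dimethoxyphenyl trifluoromethanesulfonate | COc1cc(OC)cc(OS(=O)(=O)C(F)(F)F)c1
A4 | alternative 1 | lithium boronate complex of 2-lithiated A1 and A2 | [Li+].COc1ccc(CCc2cc(OC)c3cc([B-]4(OC(C)(C)C(C)(C)O4)c4ccc(OC)cc4OC)oc3c2)cc1
A5 | alternative 1 | 2-[(2S,3S)-2-(2,4-dimethoxyphenyl)-3-(3,5-dimethoxyphenyl)-4-methoxy-6-[2-(4-methoxyphenyl)ethyl]-2,3-dihydro-1-benzofuran-2-yl]-4,4,5,5-tetramethyl-1,3,2-dioxaborolane | COc1ccc(CCc2cc(OC)c3c(c2)O[C@](B2OC(C)(C)C(C)(C)O2)(c2ccc(OC)cc2OC)[C@H]3c2cc(OC)cc(OC)c2)cc1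
A6 | alternative 2 | (2S)-2-(2,4-dimethoxyphenyl)-5-methoxy-7-[2-(4-methoxyphenyl)ethyl]-2,3-dihydro-4H-chromen-4-one | COc1ccc(CCc2cc(OC)c3c(c2)O[C@H](c2ccc(OC)cc2OC)CC3=O)cc1
A7 | alternative 2 | methyl (2S,3S)-2-(2,4-dimethoxyphenyl)-4-methoxy-6-[2-(4-methoxyphenyl)ethyl]-2,3-dihydro-1-benzofuran-3-carboxylate | COc1ccc(CCc2cc(OC)c3c(c2)O[C@H](c2ccc(OC)cc2OC)[C@H]3C(=O)OC)cc1
A8 | alternative 3 | 2-[(3,5-dimethoxyphenyl)methylidene]-5-[2-(4-methoxyphenyl)ethyl]cyclohexane-1,3-dione | COc1ccc(CCC2CC(=O)C(=Cc3cc(OC)cc(OC)c3)C(=O)C2)cc1
A9 | alternative 3 | 1-[(2,4-dimethoxyphenyl)methyl]-trans-2,5-dimethylthiolan-1-ium trifluoromethanesulfonate, one enantiomer, stereochemistry not shown | CC1CCC(C)[S+]1Cc1ccc(OC)cc1OC.[O-]S(=O)(=O)C(F)(F)F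
A10 | alternative 3 | (2S,3S)-2-(2,4-dimethoxyphenyl)-3-(3,5-dimethoxyphenyl)-6-[2-(4-methoxyphenyl)ethyl]-3,5,6,7-tetrahydro-1-benzofuran-4(2H)-one, C6 as a mixture | COc1ccc(CCC2CC(=O)C3=C(C2)O[C@H](c2ccc(OC)cc2OC)[C@H]3c2cc(OC)cc(OC)c2)cc1
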